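The ten-membered carbocycle is made by contraction of a twelve-membered cyclic ether. The route exploits the C11=C13 methylene unit on ring-fusion carbon C7 next to the vicinal oxygens on C8 (lactone O–CH) and C9 (CHOH): the C7–C8 bond is formed by a Claisen rearrangement in which the ring oxygen on C9 and two ring carbons (C13, C11) are expelled while the exocyclic formyl carbon C8 enters. One operation closes the carbocycle, sets C7 and C8, and unveils the C9 ketone and the C11=C13 methylene. The precursor is a 1-oxacyclododec-3-ene carrying the trans-epoxide, the C6 tiglate, the C10 methyl and a formyl group, used as its (Z)-silyl enol ether.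

Key step: step 16

Remark (atom labels): germacranolide labels are used throughout: ring C1–C10 with C1–C3 = CH2, C4(Me)–C5 = epoxide, C6 = CH–O-tigloyl, C7 = ring fusion, C8 = CH–O(lactone), C9 = CHOH, C10 = CHMe; C11=C13 is the methylene unit and C12 the lactone carbonyl.
Remark (assumption): aldehyde 5 is taken to be a catalogue compound.

Step 1
Reactants: 1 prop-2-yn-1-ol
Product: 3 (2E)-3-iodo-2-methylprop-2-en-1-ol, via alkenylalane 2 (not isolated)
Conditions: Me3Al, Cp2ZrCl2 (cat.), CH2Cl2, 0 °C → rt; then I2, THF, −30 → 0 °C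
Reagents that add atoms: trimethylaluminium C[Al](C)C; iodine II
Why: Negishi Zr-catalysed carboalumination is a syn addition that puts methyl on the internal and Al on the terminal carbon, and iodinolysis with retention should give the E iodide, so that the future C12 methyl is cis to the future C6.

Step 2
Reactants: 3 (2E)-3-iodo-2-methylprop-2-en-1-ol
Product: 4 (1E)-3-bromo-1-iodo-2-methylprop-1-ene
Conditions: CBr4, PPh3, CH2Cl2, 0 °C
Reagents that add atoms: carbon tetrabromide BrC(Br)(Br)Br
Why: Appel bromination of the primary allylic alcohol proceeds by SN2 at CH2 and should leave the alkene geometry untouched.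

Step 3
Reactants: 5 2-[(4-methoxybenzyl)oxy]acetaldehyde
Product: 6 (2R,3R)-1-[(4-methoxybenzyl)oxy]-3-methylpent-4-en-2-ol
Conditions: trans-2-butene, n-BuLi, KOt-Bu, THF, −45 °C; (+)-Ipc2BOMe, −78 °C; BF3·OEt2; 5, −78 °C; NaOH, H2O2
Reagents that add atoms: trans-2-butene C/C=C/C
Why: Brown crotylboration through a chair Zimmerman–Traxler transition state, in which the E-crotyl group gives the anti adduct and the (+)-Ipc2B reagent (from (−)-α-pinene) should attack the Re face, sets C10 (R); the C9 carbinol configuration is erased later.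

Step 4
Reactants: 6 (2R,3R)-1-[(4-methoxybenzyl)oxy]-3-methylpent-4-en-2-ol; 4 (1E)-3-bromo-1-iodo-2-methylprop-1-ene
Product: 7 1-({[(2R,3R)-2-{[(2E)-3-iodo-2-methylprop-2-en-1-yl]oxy}-3-methylpent-4-en-1-yl]oxy}methyl)-4-methoxybenzene
Conditions: NaH, THF–DMF, 0 °C; 4, n-Bu4NI (cat.), 0 °C → rt
Reagents that add atoms: none
Why: Williamson etherification, SN2 of the secondary alkoxide on the primary allylic bromide, installs the C9–O–C13 ether; the vinyl iodide is inert to NaH.

Step 5
Reactants: 8 pent-1-en-4-yne
Product: 10 (2E)-3-methylhexa-2,5-dien-1-ol, via alkenylalane 9 (not isolated)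
Conditions: Me3Al, Cp2ZrCl2 (cat.), CH2Cl2, rt; n-BuLi, THF, −78 °C; (CH2O)n, −78 °C → rt
Reagents that add atoms: trimethylaluminium C[Al](C)C; formaldehyde (as paraformaldehyde) C=O
Why: Negishi carboalumination takes the alkyne in preference to the terminal alkene, and hydroxymethylation of the derived alanate with retention should give the E trisubstituted allylic alcohol (future C4=C5, C6).

Step 6
Reactants: 10 (2E)-3-methylhexa-2,5-dien-1-ol
Product: 11 [(2R,3R)-3-methyl-3-(prop-2-en-1-yl)oxiran-2-yl]methanol
Conditions: Ti(Oi-Pr)4 (cat.), D-(−)-diethyl tartrate (cat.), t-BuOOH, 4 Å MS, CH2Cl2, −20 °C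
Reagents that add atoms: tert-butyl hydroperoxide CC(C)(C)OO
Why: Sharpless asymmetric epoxidation of the allylic alcohol with D-(−)-tartrate should deliver oxygen to the face that gives the (2R,3R)-epoxide (C5 and C4 of the target, by analogy with geraniol), and the isolated vinyl group does not react.

Step 7
Reactants: 7 the iodo-allyl ether from step 4; 11 [(2R,3R)-3-methyl-3-(prop-2-en-1-yl)oxiran-2-yl]methanol
Product: 12 [(2R,3R)-3-[(4R,5R)-5-{[(2E)-3-iodo-2-methylprop-2-en-1-yl]oxy}-6-[(4-methoxybenzyl)oxy]-4-methylhex-2-en-1-yl]-3-methyloxiran-2-yl]methanol (E/Z mixture at the new C1=C2 alkene)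
Conditions: Hoveyda–Grubbs II (5 mol%), 11 (3 equiv), CH2Cl2, 40 °C
Reagents that add atoms: none
Why: Olefin cross-metathesis between the slowly dimerising branched allylic olefin 7 and an excess of the unhindered terminal olefin 11 should favour the cross product; the trisubstituted iodoalkene does not engage and the alkene geometry is irrelevant.

Step 8
Reactants: 12 the cross-metathesis product
Product: 13 [(2R,3R)-3-[(4R,5R)-5-{[(2E)-3-iodo-2-methylprop-2-en-1-yl]oxy}-6-[(4-methoxybenzyl)oxy]-4-methylhexyl]-3-methyloxiran-2-yl]methanol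
Conditions: 2-nitrobenzenesulfonylhydrazide, Et3N, CH2Cl2, rt
Reagents that add atoms: none
Why: Diimide reduction should saturate only the 1,2-disubstituted alkene and leave the trisubstituted vinyl iodide, the epoxide and the PMB ether.

Step 9
Reactants: 13 the saturated epoxy alcohol
Product: 14 (2S,3R)-3-[(4R,5R)-5-{[(2E)-3-iodo-2-methylprop-2-en-1-yl]oxy}-6-[(4-methoxybenzyl)oxy]-4-methylhexyl]-3-methyloxirane-2-carbaldehyde (same spatial arrangement as 13; the descriptor changes by priority only)
Conditions: Dess–Martin periodinane, NaHCO3, CH2Cl2, 0 °C → rt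
Reagents that add atoms: none
Why: Buffered Dess–Martin oxidation of the primary epoxy alcohol should give the epoxy aldehyde (C6) without epimerisation at C5.

Step 10
Reactants: 14 the iodo epoxy aldehyde
Product: 15 twelve-membered cyclic ether O–C13H2–C11(Me)=C7H–C6H(OH)–C5H(–O–)C4(Me)–(CH2)3–C10H(Me)–C9H(CH2OPMB)–O, (E)-alkene, both C6 epimers
Conditions: CrCl2, NiCl2 (cat.), DMSO–THF, rt, 3 mM (slow addition)
Reagents that add atoms: none
Why: Intramolecular Nozaki–Hiyama–Kishi coupling of the alkenyl iodide with the aldehyde should close the 12-membered ring at C6–C7 with retention of the E geometry; the C6 epimers converge in the next two steps.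

Step 11
Reactants: 15 the macrocyclic allylic alcohols
Product: 16 macrocyclic α,β-epoxy-α′,β′-enone (C6 ketone)
Conditions: Dess–Martin periodinane, NaHCO3, CH2Cl2, 0 °C → rt
Reagents that add atoms: none
Why: Dess–Martin oxidation of the allylic alcohol converts both C6 epimers into one epoxy enone.

Step 12
Reactants: 16 the macrocyclic epoxy enone
Product: 17 macrocyclic (6R)-allylic alcohol, erythro to the epoxide
Conditions: Zn(BH4)2, Et2O, −20 °C
Reagents that add atoms: none
Why: Chelation-controlled 1,2-reduction of an α,β-epoxy ketone, in which zinc bridges the carbonyl and epoxide oxygens and hydride arrives from the side of H5, should give the erythro (anti) epoxy alcohol and thus C6 (R).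

Step 13
Reactants: 17 the macrocyclic (6R)-alcohol
Product: 18 macrocyclic C6 tiglate
Conditions: tigloyl chloride, Et3N, DMAP (cat.), CH2Cl2, 0 °C → rt
Reagents that add atoms: (2E)-2-methylbut-2-enoyl chloride C/C=C(\C)C(Cl)=O
Why: DMAP-catalysed acylation of the only free hydroxyl installs the tiglate before any second hydroxyl exists, so no later differentiation of C6–OH from C9–OH is needed.

Step 14
Reactants: 18 the macrocyclic tiglate
Product: 19 macrocyclic primary alcohol (C8–OH)
Conditions: DDQ, CH2Cl2–pH 7 buffer, 0 °C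
Reagents that add atoms: none
Why: Oxidative cleavage of the PMB ether by DDQ should spare the tiglate, the epoxide and the allylic ether.

Step 15
Reactants: 19 the macrocyclic primary alcohol
Product: 20 twelve-membered ether aldehyde (formyl C8 on C9)
Conditions: Dess–Martin periodinane, NaHCO3, CH2Cl2, 0 °C → rt
Reagents that add atoms: none
Why: Dess–Martin oxidation gives the α-alkoxy aldehyde, whose C9 configuration no longer matters because C9 becomes sp2 in the next step.

Step 16
Reactants: 20 the twelve-membered ether aldehyde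
Product: 23 ten-membered α-hydroxy ketone (C8–OH, C9=O, 2-propenyl on C7), via silyl enol ether 21 (not isolated), via α-silyloxy ketone 22 (not isolated)
Conditions: KHMDS, THF–PhMe, −78 °C; TMSCl–Et3N, −78 → 0 °C; PhMe, 110 °C; citric acid, MeOH, 0 °C
Reagents that add atoms: none
Why: Deprotonation of the single α-H of 20 gives the potassium enolate chelated between O8 and the ring oxygen, which is trapped as the (Z)-silyl enol ether 21; on heating, this allyl vinyl ether undergoes a concerted [3,3] shift in which C8 bonds to C7 as the C13–O bond breaks, so the ring oxygen becomes the C9 ketone oxygen and C13/C11 leave the ring as the 2-propenyl group (12 → 10), and mild acid then removes the TMS group of 22. The closest known reaction types are the Claisen rearrangement of enol derivatives of α-allyloxy carbonyl compounds and the Claisen ring contraction of methylenated macrolides. The carbocycle is closed by sigmatropic C–C bond formation in a six-membered chair transition state spanned by the seven-atom C10–C6 tether, not by a Baldwin-type cyclisation. C7 is controlled by C6: A(1,3) strain with the cis C12 methyl holds H6 in the alkene plane and C8 adds to the face anti to the tigloyloxy group, the face from which the tether approaches. C8 is controlled by the two alkene geometries in the chair, the (Z)-siloxy group being pseudo-axial and C6 (trans to C13) pseudo-equatorial, which gives the anti C8–O/C7–C6 relationship of the target. The step needs chair over boat and enolisation of the aldehyde in the presence of the tiglate; the long tether accommodates the chair with C6 equatorial, and the aldehyde α-H is by far the most acidic site at −78 °C.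

Step 17
Reactants: 23 the ten-membered α-hydroxy ketone
Product: 24 ten-membered 8,9-diol
Conditions: Zn(BH4)2, Et2O–CH2Cl2, −30 → 0 °C
Reagents that add atoms: none
Why: Chelation-controlled reduction of the α-hydroxy ketone, with hydride arriving anti to C7 in the zinc chelate, should give the anti (erythro) 8,9-diol and thus C9 (R); the tiglate and epoxide are not reduced.

Step 18
Reactants: 24 the ten-membered 8,9-diol
Product: 25 ten-membered triol with C12–OH (2-(hydroxymethyl)vinyl group on C7)
Conditions: SeO2 (0.5 equiv), t-BuOOH, CH2Cl2, rt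
Reagents that add atoms: selenium dioxide O=[Se]=O; tert-butyl hydroperoxide CC(C)(C)OO
Why: Sharpless SeO2/t-BuOOH allylic oxidation (ene reaction then [2,3] shift) should hydroxylate the methyl of the 1,1-disubstituted alkene, while the electron-poor tiglate alkene does not react.

Step 19
Reactants: 25 the C12 allylic alcohol
Product: 27 target (4R,5R,6R,7S,8S,9R,10R)-4,5-epoxy-9-hydroxy-6-tigloyloxy-germacr-11(13)-en-8,12-olide, via lactol 26 (not isolated)
Conditions: TEMPO (cat.), PhI(OAc)2, CH2Cl2, rt
Reagents that add atoms: none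
Why: Oxoammonium oxidation of the primary allylic alcohol to the enal, closure of the five-membered lactol onto the C8 hydroxyl and a second oxidation should give the trans-fused α-methylene-γ-butyrolactone; the secondary C9–OH is oxidised much more slowly and C6 is blocked as the tiglate.

Compound list
1 | prop-2-yn-1-ol | C#CCO | starting material
2 | dimethyl[(1E)-3-(dimethylalumanyloxy)-2-methylprop-1-en-1-yl]alumane | C[Al](C)OC/C(C)=C/[Al](C)C | intermediate
3 | (2E)-3-iodo-2-methylprop-2-en-1-ol | OC/C(C)=C/I | intermediate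
4 | (1E)-3-bromo-1-iodo-2-methylprop-1-ene | BrC/C(C)=C/I | intermediate
5 | 2-[(4-methoxybenzyl)oxy]acetaldehyde | COc1ccc(COCC=O)cc1 | starting material
6 | (2R,3R)-1-[(4-methoxybenzyl)oxy]-3-methylpent-4-en-2-ol | COc1ccc(COC[C@H](O)[C@H](C)C=C)cc1 | intermediate
7 | 1-({[(2R,3R)-2-{[(2E)-3-iodo-2-methylprop-2-en-1-yl]oxy}-3-methylpent-4-en-1-yl]oxy}methyl)-4-methoxybenzene | COc1ccc(COC[C@H](OC/C(C)=C/I)[C@H](C)C=C)cc1 | intermediate
8 | pent-1-en-4-yne | C=CCC#C | starting material
9 | dimethyl[(1E)-2-methylpenta-1,4-dien-1-yl]alumane | C=CC/C(C)=C/[Al](C)C | intermediate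
10 | (2E)-3-methylhexa-2,5-dien-1-ol | C=CC/C(C)=C/CO | intermediate
11 | [(2R,3R)-3-methyl-3-(prop-2-en-1-yl)oxiran-2-yl]methanol | C=CC[C@@]1(C)O[C@@H]1CO | intermediate
12 | cross-metathesis product, C1=C2 alkene as E/Z mixture, (4R,5R) side chain on the (2R,3R)-epoxy alcohol | COc1ccc(COC[C@H](OC/C(C)=C/I)[C@H](C)C=CC[C@@]2(C)O[C@@H]2CO)cc1 | intermediate
13 | saturated iodo epoxy alcohol (C1–C3 = CH2; C4, C5, C9, C10 as in 12) | COc1ccc(COC[C@H](OC/C(C)=C/I)[C@H](C)CCC[C@@]2(C)O[C@@H]2CO)cc1 | intermediate
14 | iodo epoxy aldehyde (C6 = CHO; stereocentres spatially as in 13) | COc1ccc(COC[C@H](OC/C(C)=C/I)[C@H](C)CCC[C@@]2(C)O[C@@H]2C=O)cc1 | intermediate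
15 | twelve-membered cyclic ether, C6 carbinol (both epimers), (E)-C7=C11, trans-4,5-epoxide, CH2OPMB on C9 | COc1ccc(COC[C@H]2[C@H](C)CCC[C@@]3(C)O[C@@H]3C(O)/C=C(C)/CO2)cc1 | intermediate
16 | twelve-membered epoxy enone (C6 ketone) | COc1ccc(COC[C@H]2[C@H](C)CCC[C@@]3(C)O[C@@H]3C(=O)/C=C(C)/CO2)cc1 | intermediate
17 | twelve-membered (6R)-allylic alcohol, erythro to the epoxide | COc1ccc(COC[C@H]2[C@H](C)CCC[C@@]3(C)O[C@@H]3[C@H](O)/C=C(C)/CO2)cc1 | intermediate
18 | twelve-membered C6 tiglate, CH2OPMB on C9 | COc1ccc(COC[C@H]2[C@H](C)CCC[C@@]3(C)O[C@@H]3[C@H](OC(=O)/C(C)=C/C)/C=C(C)/CO2)cc1 | intermediate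
19 | twelve-membered C6 tiglate, CH2OH (C8) on C9 | OC[C@H]1[C@H](C)CCC[C@@]2(C)O[C@@H]2[C@H](OC(=O)/C(C)=C/C)/C=C(C)/CO1 | intermediate
20 | twelve-membered C6 tiglate, CHO (C8) on C9 | O=C[C@H]1[C@H](C)CCC[C@@]2(C)O[C@@H]2[C@H](OC(=O)/C(C)=C/C)/C=C(C)/CO1 | intermediate
21 | (Z)-trimethylsilyl enol ether of 20 (C8=C9, OSi cis to the ring oxygen) | C[Si](C)(C)O/C=C1/[C@H](C)CCC[C@@]2(C)O[C@@H]2[C@H](OC(=O)/C(C)=C/C)/C=C(C)/CO1 | intermediate
22 | ten-membered 8-trimethylsilyloxy-9-ketone with 2-propenyl on C7 (C4–C8, C10 spatially as in 27) | C[Si](C)(C)O[C@@H]1C(=O)[C@H](C)CCC[C@@]2(C)O[C@@H]2[C@H](OC(=O)/C(C)=C/C)[C@H]1C(C)=C | intermediate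
23 | ten-membered (4R,5R,6R,7S,8S,10R)-8-hydroxy-9-ketone, 6-tiglate, 4,5-epoxide, 7-(prop-1-en-2-yl) | O[C@@H]1C(=O)[C@H](C)CCC[C@@]2(C)O[C@@H]2[C@H](OC(=O)/C(C)=C/C)[C@H]1C(C)=C | intermediate
24 | ten-membered (8S,9R)-8,9-diol, otherwise as 23 | O[C@@H]1[C@H](O)[C@H](C)CCC[C@@]2(C)O[C@@H]2[C@H](OC(=O)/C(C)=C/C)[C@H]1C(C)=C | intermediate
25 | ten-membered 8,9-diol with 7-(3-hydroxyprop-1-en-2-yl) group (C12–OH) | O[C@@H]1[C@H](O)[C@H](C)CCC[C@@]2(C)O[C@@H]2[C@H](OC(=O)/C(C)=C/C)[C@H]1C(CO)=C | intermediate
26 | 8,12-lactol (hemiacetal at C12, both anomers) | C=C1C(O)O[C@@H]2[C@H](O)[C@H](C)CCC[C@@]3(C)O[C@@H]3[C@H](OC(=O)/C(C)=C/C)[C@@H]12 | intermediate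
27 | (4R,5R,6R,7S,8S,9R,10R)-4,5-epoxy-9-hydroxy-6-[(2E)-2-methylbut-2-enoyloxy]germacr-11(13)-en-8,12-olide | C=C1C(=O)O[C@@H]2[C@H](O)[C@H](C)CCC[C@@]3(C)O[C@@H]3[C@H](OC(=O)/C(C)=C/C)[C@@H]12 | target

Total step count: 19. Longest linear sequence: 16 steps (1 → 3 → 4 → 7 → 12 → … → 27; steps 1, 2, 4 and 7–19).

Steps most likely to fail

1. Step 16 (key step). The enol-ether geometry may erode during enolisation and silylation, and the shift may leak through a boat or through the other face of the allyl unit, which would scramble C7 and C8. The contraction may also stall as ring strain builds up. The fallback sets out from 20 and returns at 23; it separates the C8 oxygen from the contraction. Aldehyde 20 is converted (KHMDS, TBSCl) into the tert-butyldimethylsilyl enol ether F1, whose geometry no longer matters. Chemoselective ozonolysis of this electron-rich alkene (O3, CH2Cl2–pyridine, −78 °C; Me2S) excises C8 and leaves the twelve-membered lactone F2. Tebbe methylenation (THF–pyridine, −40 → 0 °C) should take the unconjugated lactone carbonyl in preference to the conjugated tiglate and give the 2-methylene oxacycle F3. Its Claisen ring contraction (PhMe, 110 °C) through an unsubstituted methylene terminus should give the ten-membered ketone F4. Kinetic enolisation towards the C8 methylene (KHMDS, −78 °C) and hydroxylation with the Davis oxaziridine anti to the C7 substituent should then give 23.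

2. Step 10. Oligomerisation may compete with closure of the twelve-membered ring, and Cr(II) may attack the epoxy aldehyde. The fallback sets out from 7 and 11 and returns at 15; it moves the ring closure to the unfunctionalised C1–C2 bond. Alcohol 11 is oxidised (Dess–Martin) to the epoxy aldehyde F5, which is coupled intermolecularly with 7 (CrCl2, NiCl2 cat.) to the acyclic allylic alcohol F6. Ring-closing metathesis between its two monosubstituted alkenes (Grubbs II, CH2Cl2, 40 °C, 2 mM) should give the cyclic diene F7. Diimide reduction of the disubstituted alkene (as in step 8) then gives 15.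

3. Step 18. The ene step may abstract the C7 methine hydrogen instead of a methyl hydrogen, the alcohol may over-oxidise, and selenous acid may open the epoxide. The fallback sets out from 24 and returns at 26. Ene-type allylic chlorination of the 1,1-disubstituted alkene (NaOCl, CeCl3·7H2O, CH2Cl2–H2O, 0 °C) should give the allylic chloride F8. Oxidation with 4-methylmorpholine N-oxide (MeCN, rt) should convert it into the enal F9, which closes onto the C8 hydroxyl to lactol 26. Lactol 26 is oxidised to 27 under the conditions of step 19.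

Further compounds
F1 | step 16 | tert-butyldimethylsilyl enol ether of 20 (either C8=C9 geometry) | CC(C)(C)[Si](C)(C)OC=C1[C@H](C)CCC[C@@]2(C)O[C@@H]2[C@H](OC(=O)/C(C)=C/C)/C=C(C)/CO1
F2 | step 16 | twelve-membered lactone (C9 carbonyl, O–C13), C6 tiglate | O=C1[C@H](C)CCC[C@@]2(C)O[C@@H]2[C@H](OC(=O)/C(C)=C/C)/C=C(C)/CO1
F3 | step 16 | 2-methylene oxacycle (exocyclic C8H2=C9) | C=C1[C@H](C)CCC[C@@]2(C)O[C@@H]2[C@H](OC(=O)/C(C)=C/C)/C=C(C)/CO1
F4 | step 16 | ten-membered 9-ketone with C8H2 and 2-propenyl on C7 | C1C(=O)[C@H](C)CCC[C@@]2(C)O[C@@H]2[C@H](OC(=O)/C(C)=C/C)[C@H]1C(C)=C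
F5 | step 10 | (2S,3R)-3-methyl-3-(prop-2-en-1-yl)oxirane-2-carbaldehyde | C=CC[C@@]1(C)O[C@@H]1C=O
F6 | step 10 | acyclic allylic alcohol from 7 and F5 (both C6 epimers) | COc1ccc(COC[C@H](OC/C(C)=C/C(O)[C@H]2O[C@]2(C)CC=C)[C@H](C)C=C)cc1
F7 | step 10 | twelve-membered cyclic diene (additional C1=C2 alkene, E/Z) | COc1ccc(COC[C@H]2[C@H](C)C=CC[C@@]3(C)O[C@@H]3C(O)/C=C(C)/CO2)cc1
F8 | step 18 | ten-membered 8,9-diol with 7-(3-chloroprop-1-en-2-yl) group | O[C@@H]1[C@H](O)[C@H](C)CCC[C@@]2(C)O[C@@H]2[C@H](OC(=O)/C(C)=C/C)[C@H]1C(CCl)=C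
F9 | step 18 | ten-membered 8,9-diol with 7-(3-oxoprop-1-en-2-yl) group | O[C@@H]1[C@H](O)[C@H](C)CCC[C@@]2(C)O[C@@H]2[C@H](OC(=O)/C(C)=C/C)[C@H]1C(C=O)=C
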